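**Retrosynthetic overview**
1. The target is (2S)-6-(1,1-dimethylallyl)eriodictyol. The C6 side chain comes from an Eu(III)-catalysed Claisen shift of a 5-O-prenyl ether (C6 is the only free ortho position), followed by one global acidolysis.
2. Ring C (O1–C2–C3–C4–C4a–C8a) is cut at O1–C8a and C4–C4a, giving aryne 17 (C4a≡C8a of ring A) and (S)-4-aryloxetan-2-one 7. The four-membered lactone is expanded by two atoms to the pyranone by insertion of the aryne into the acyl C4–O1 bond.
3. Enabling feature: O1–C2–C3–C4(=O) of ring C is a β-oxy-carbonyl array whose two ends sit on adjacent A-ring carbons, i.e. a strained β-lactone plus a benzyne. The C5 oxygen next to C4a steers O1 to C8a and the acyl carbon to C4a. C2 lies on no breaking bond, so its (S) configuration is set beforehand by transfer hydrogenation.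
4. Lactone 7 comes from 3,4-diacetoxybenzaldehyde (Roskamp, ATH, hydrogenolysis, lactonisation). Aryne precursor 16 comes from phloroglucinol (bis-MOM ether, carbamate-directed ortho-silylation, triflation).
5. Ring order: rings A and B are bought; the oxetanone ring is closed in step 4 and becomes pyranone ring C in step 9.

Key step: step 9

Remark: the SMILES encodes the (2S)-flavanone; 1, 2, 8 and 20 are taken as catalogue compounds.

**Step 1**
Reactants: 1 3,4-diacetoxybenzaldehyde; 2 benzyl diazoacetate
Product: 3 benzyl 3-(3,4-diacetoxyphenyl)-3-oxopropanoate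
Conditions: NbCl5 (5 mol %), CH2Cl2, rt
Reagents that add atoms: none
Why: Roskamp homologation, in which the Lewis-acid-activated aldehyde is attacked by the diazo carbon and a 1,2-hydride shift with loss of N2 should give the β-keto ester while the aryl acetates stay untouched.

**Step 2**
Reactants: 3 benzyl 3-(3,4-diacetoxyphenyl)-3-oxopropanoate
Product: 4 benzyl (S)-3-(3,4-diacetoxyphenyl)-3-hydroxypropanoate
Conditions: RuCl(p-cymene)[(S,S)-TsDPEN] (1 mol %), HCO2H–Et3N (5:2), EtOAc, 30 °C
Reagents that add atoms: none
Why: Noyori–Ikariya asymmetric transfer hydrogenation of the aryl ketone, in which the (S,S)-catalyst should deliver hydride to the Re face through the CH/π-controlled six-membered transition state (as for acetophenone → (S)-1-phenylethanol) and so set the (S)-carbinol, the future C2, by catalyst control.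

**Step 3**
Reactants: 4 benzyl (S)-3-(3,4-diacetoxyphenyl)-3-hydroxypropanoate
Product: 5 (S)-3-(3,4-diacetoxyphenyl)-3-hydroxypropanoic acid
Conditions: H2 (1 atm), 10 % Pd/C, EtOAc, rt
Reagents that add atoms: none
Why: Hydrogenolysis of the benzyl ester under neutral conditions, where the benzylic secondary alcohol on the electron-poor ring should cleave far more slowly and the aryl acetates are inert.

**Step 4**
Reactants: 5 (S)-3-(3,4-diacetoxyphenyl)-3-hydroxypropanoic acid
Product: 7 (S)-4-(3,4-diacetoxyphenyl)oxetan-2-one, via mixed carboxylic–sulfonic anhydride 6 (not isolated)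
Conditions: PhSO2Cl (2 equiv), pyridine, 0–4 °C
Reagents that add atoms: none
Why: Adam-type β-lactonisation in which the carboxyl group is activated and the β-hydroxyl closes the four-membered ring by 4-exo-trig acyl substitution, so the carbinol C–O bond is untouched and (S) is retained, while the acetoxy groups should suppress benzylic ionisation and decarboxylation.

**Step 5**
Reactants: 8 phloroglucinol
Product: 9 3,5-bis(methoxymethoxy)phenol
Conditions: MOMCl (2.0 equiv), i-Pr2NEt (2.2 equiv), CH2Cl2–THF, 0 °C → rt; chromatography
Reagents that add atoms: chloromethyl methyl ether, COCCl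
Why: O-Alkylation of the phenol with the α-chloro ether; bis-etherification of the C3-symmetric triol can give only one constitutional isomer, which should be separable from the mono- and tris-ethers of the statistical mixture.

**Step 6**
Reactants: 9 3,5-bis(methoxymethoxy)phenol
Product: 10 3,5-bis(methoxymethoxy)phenyl N-isopropylcarbamate
Conditions: i-PrNCO (1.2 equiv), Et3N (10 mol %), CH2Cl2, rt
Reagents that add atoms: isopropyl isocyanate, CC(C)N=C=O
Why: Base-catalysed addition of the phenol to the isocyanate (carbamoylation) installs the directing group that later serves as the masked triflate oxygen.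

**Step 7**
Reactants: 10 3,5-bis(methoxymethoxy)phenyl N-isopropylcarbamate
Product: 14 3,5-bis(methoxymethoxy)-2-(trimethylsilyl)phenyl N-isopropylcarbamate, via N-TBS carbamate 11 (not isolated), via ortho-lithiated N-TBS carbamate 12 (not isolated), via N-TBS C-TMS carbamate 13 (not isolated)
Conditions: TBSOTf (1.05 equiv), TMEDA, Et2O, 0 °C → rt; n-BuLi, TMEDA, −78 °C; TMSCl, −78 °C → rt; aq. citric acid
Reagents that add atoms: chlorotrimethylsilane, C[Si](C)(C)Cl
Why: Snieckus–Hoppe directed ortho-metalation, in which the N-silylated carbamate is the strongest directing group and the site between it and an OMOM group is activated cooperatively, so lithiation and TMSCl trapping should occur there before the N–Si bond is hydrolysed on work-up.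

**Step 8**
Reactants: 14 3,5-bis(methoxymethoxy)-2-(trimethylsilyl)phenyl N-isopropylcarbamate
Product: 16 3,5-bis(methoxymethoxy)-2-(trimethylsilyl)phenyl trifluoromethanesulfonate, via 2-silylphenol 15 (not isolated)
Conditions: DBU (1.5 equiv), Et2NH (1.2 equiv), MeCN, 40 °C; then PhNTf2 (1.5 equiv), rt
Reagents that add atoms: N-phenylbis(trifluoromethanesulfonimide), O=S(=O)(N(c1ccccc1)S(=O)(=O)C(F)(F)F)C(F)(F)F
Why: E1cB cleavage of the N-monoalkyl carbamate (the isocyanate is scavenged by Et2NH) should free the hindered phenoxide, which is triflated in the same flask to give a Kobayashi-type aryne precursor.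

**Step 9**
Reactants: 7 (S)-4-(3,4-diacetoxyphenyl)oxetan-2-one (1.5 equiv); 16 3,5-bis(methoxymethoxy)-2-(trimethylsilyl)phenyl trifluoromethanesulfonate
Product: 18 (2S)-3',4'-di-O-acetyl-5,7-bis-O-(methoxymethyl)eriodictyol [(S)-2-(3,4-diacetoxyphenyl)-5,7-bis(methoxymethoxy)chroman-4-one], via aryne 17 (not isolated)
Conditions: CsF (2.5 equiv), MeCN–toluene (1:1), 0 °C → rt; 16 added slowly to 7
Reagents that add atoms: none
Why: Proposed new method: fluoride-induced 1,2-elimination of 16 gives the 3,5-dialkoxyaryne 17, which is attacked at the carbon remote from the flanking OMOM group by the ring oxygen of 7 (ester resonance is weak in the strained oxetan-2-one, so this oxygen is ether-like; alternatively fluoride opens 7 reversibly to the β-alkoxy acyl fluoride, whose alkoxide arylates), and the aryl anion formed next to the OMOM group then attacks the acyl carbon so that the C(acyl)–O bond breaks with release of four-ring strain, the net result being σ-insertion of the aryne into the C4–O1 bond. The closest known reactions are the insertion of arynes into the amide N–C(=O) bond of β-lactams, which gives 2,3-dihydroquinolin-4-ones by the same 4→6 ring expansion, and the formal C–O insertion of arynes into carboxylic acids to give o-hydroxyaryl ketones. Ring C is thus closed by ring expansion of the oxetanone: O1–C8a by nucleophilic addition to the aryne, and C4–C4a by intramolecular acyl substitution through a benzoxete-type four-membered transition structure (6-exo-trig on the acyl fluoride in the relay variant). No stereocentre is formed, and C2 should keep the (S) configuration of 7 because none of its bonds is broken in either pathway. The step needs regioselectivity (O to C8a, acyl to C4a), secured by the inductive and distortion bias of the 3-alkoxy group on the aryne, and chemoselectivity over base-induced β-elimination of 7 and retro-oxa-Michael opening of 18, for which low temperature, slow aryne generation and the electron-poor diacetoxyaryl group (which also disfavours ionisation of the benzylic C–O bond) are relied on.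

**Step 10**
Reactants: 18 (2S)-3',4'-di-O-acetyl-5,7-bis-O-(methoxymethyl)eriodictyol
Product: 19 (2S)-3',4'-di-O-acetyl-7-O-(methoxymethyl)eriodictyol (5-OH free)
Conditions: MgBr2·OEt2 (3 equiv), Et2O–CH2Cl2, 0 °C → rt
Reagents that add atoms: none
Why: Chelation-controlled Lewis-acid cleavage of an acetal ether, in which Mg(II) bridges the C4 carbonyl and the peri 5-oxygen and bromide removes the methoxymethyl group there, while the unchelated 7-OMOM and the acetates should remain.

**Step 11**
Reactants: 19 (2S)-3',4'-di-O-acetyl-7-O-(methoxymethyl)eriodictyol; 20 3-methylbut-2-en-1-ol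
Product: 21 (2S)-3',4'-di-O-acetyl-7-O-(methoxymethyl)-5-O-(3-methylbut-2-enyl)eriodictyol
Conditions: PPh3, DIAD, THF, 0 °C → rt
Reagents that add atoms: none
Why: Mitsunobu O-alkylation of the hydrogen-bonded 5-phenol by SN2 at the primary allylic carbon under neutral conditions, which avoids base-mediated retro-oxa-Michael racemisation at C2.

**Step 12**
Reactants: 21 (2S)-3',4'-di-O-acetyl-7-O-(methoxymethyl)-5-O-(3-methylbut-2-enyl)eriodictyol
Product: 23 (2S)-3',4'-di-O-acetyl-6-(2-methylbut-3-en-2-yl)-7-O-(methoxymethyl)eriodictyol, via ortho-dienone 22 (not isolated)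
Conditions: Eu(fod)3 (10 mol %), CHCl3, 60 °C, sealed tube
Reagents that add atoms: none
Why: Eu(III)-catalysed aromatic Claisen [3,3] rearrangement, in which chelation between C4=O and the 5-ether oxygen should accelerate the shift to C6 (the only free ortho position) and tautomerisation of the dienone gives the 1,1-dimethylallyl phenol, the low temperature being chosen so that the follow-up Cope shift to C8 should not set in and C2 is not involved.

**Step 13**
Reactants: 23 (2S)-3',4'-di-O-acetyl-6-(2-methylbut-3-en-2-yl)-7-O-(methoxymethyl)eriodictyol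
Product: 24 (2S)-5,7,3',4'-tetrahydroxy-6-(2-methylbut-3-en-2-yl)flavanone (target)
Conditions: HCl (1.25 M in MeOH), 40 °C
Reagents that add atoms: none
Why: Acid-catalysed acetal methanolysis and transesterification of the aryl acetates in one operation, where acidic rather than basic conditions should protect C2 from retro-oxa-Michael racemisation and the monosubstituted alkene is a poor site for protonation.

**Compound list**
1 | 3,4-diacetoxybenzaldehyde | CC(=O)Oc1ccc(C=O)cc1OC(C)=O | starting material
2 | benzyl diazoacetate | [N-]=[N+]=CC(=O)OCc1ccccc1 | starting material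
3 | benzyl 3-(3,4-diacetoxyphenyl)-3-oxopropanoate | CC(=O)Oc1ccc(C(=O)CC(=O)OCc2ccccc2)cc1OC(C)=O | intermediate
4 | benzyl (S)-3-(3,4-diacetoxyphenyl)-3-hydroxypropanoate | O=C(OCc1ccccc1)C[C@@H](c1ccc(OC(C)=O)c(OC(C)=O)c1)O | intermediate
5 | (S)-3-(3,4-diacetoxyphenyl)-3-hydroxypropanoic acid | OC(=O)C[C@@H](c1ccc(OC(C)=O)c(OC(C)=O)c1)O | intermediate
6 | mixed anhydride of 5 with benzenesulfonic acid (not isolated) | O=C(OS(=O)(=O)c1ccccc1)C[C@@H](c1ccc(OC(C)=O)c(OC(C)=O)c1)O | intermediate
7 | (S)-4-(3,4-diacetoxyphenyl)oxetan-2-one | O=C1C[C@@H](c2ccc(OC(C)=O)c(OC(C)=O)c2)O1 | intermediate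
8 | phloroglucinol (benzene-1,3,5-triol) | Oc1cc(O)cc(O)c1 | starting material
9 | 3,5-bis(methoxymethoxy)phenol | COCOc1cc(O)cc(OCOC)c1 | intermediate
10 | 3,5-bis(methoxymethoxy)phenyl N-isopropylcarbamate | CC(C)NC(=O)Oc1cc(OCOC)cc(OCOC)c1 | intermediate
11 | N-(tert-butyldimethylsilyl) derivative of 10 (not isolated) | CC(C)N(C(=O)Oc1cc(OCOC)cc(OCOC)c1)[Si](C)(C)C(C)(C)C | intermediate
12 | 2-lithio derivative of 11, Li between the carbamate oxygen and an OMOM group (not isolated) | CC(C)N(C(=O)Oc1cc(OCOC)cc(OCOC)c1[Li])[Si](C)(C)C(C)(C)C | intermediate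
13 | N-(tert-butyldimethylsilyl) derivative of 14 (not isolated) | CC(C)N(C(=O)Oc1cc(OCOC)cc(OCOC)c1[Si](C)(C)C)[Si](C)(C)C(C)(C)C | intermediate
14 | 3,5-bis(methoxymethoxy)-2-(trimethylsilyl)phenyl N-isopropylcarbamate | CC(C)NC(=O)Oc1cc(OCOC)cc(OCOC)c1[Si](C)(C)C | intermediate
15 | 3,5-bis(methoxymethoxy)-2-(trimethylsilyl)phenol (not isolated) | Oc1cc(OCOC)cc(OCOC)c1[Si](C)(C)C | intermediate
16 | 3,5-bis(methoxymethoxy)-2-(trimethylsilyl)phenyl trifluoromethanesulfonate | O=S(=O)(Oc1cc(OCOC)cc(OCOC)c1[Si](C)(C)C)C(F)(F)F | intermediate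
17 | 3,5-bis(methoxymethoxy)benzyne (not isolated) | COCOC1=CC(OCOC)=CC#C1 | intermediate
18 | (2S)-3',4'-di-O-acetyl-5,7-bis-O-(methoxymethyl)eriodictyol | COCOc1cc2c(c(OCOC)c1)C(=O)C[C@@H](c1ccc(OC(C)=O)c(OC(C)=O)c1)O2 | intermediate
19 | (2S)-3',4'-di-O-acetyl-7-O-(methoxymethyl)eriodictyol | COCOc1cc2c(c(O)c1)C(=O)C[C@@H](c1ccc(OC(C)=O)c(OC(C)=O)c1)O2 | intermediate
20 | 3-methylbut-2-en-1-ol (prenol) | CC(C)=CCO | starting material
21 | (2S)-3',4'-di-O-acetyl-7-O-(methoxymethyl)-5-O-(3-methylbut-2-enyl)eriodictyol | COCOc1cc2c(c(OCC=C(C)C)c1)C(=O)C[C@@H](c1ccc(OC(C)=O)c(OC(C)=O)c1)O2 | intermediate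
22 | 6-(2-methylbut-3-en-2-yl) cyclohexa-2,4-dienone tautomer of 23, C6 sp3 (not isolated) | C=CC(C)(C)C1C(OCOC)=CC2=C(C1=O)C(=O)C[C@@H](c1ccc(OC(C)=O)c(OC(C)=O)c1)O2 | intermediate
23 | (2S)-3',4'-di-O-acetyl-6-(2-methylbut-3-en-2-yl)-7-O-(methoxymethyl)eriodictyol | COCOc1cc2c(c(O)c1C(C)(C)C=C)C(=O)C[C@@H](c1ccc(OC(C)=O)c(OC(C)=O)c1)O2 | intermediate
24 | (2S)-5,7,3',4'-tetrahydroxy-6-(2-methylbut-3-en-2-yl)flavanone | C=CC(C)(C)c1c(O)cc2c(c1O)C(=O)C[C@@H](c1ccc(O)c(O)c1)O2 | target

**Step count and risks**
Total step count: 13. Longest linear sequence: 9 steps (8 → 24 through steps 5–13; equally 1 → 24 through steps 1–4 and 9–13).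

Steps most likely to fail:

1. Step 9 (proposed method). The lactone oxygen may be too weak a nucleophile, so the aryne would be lost to fluoride or to oligomers. Fluoride may start ring-opening polymerisation of 7. Base-induced β-elimination of 7 or retro-oxa-Michael opening of 18 would erode the enantiomeric purity, which should be checked on 18 before going on. The fallback uses known chemistry and closes ring C directly: it sets out from 3 and 9 and comes back at 18. Transfer hydrogenation of 3 with the (R,R)-TsDPEN catalyst would give benzyl (R)-3-(3,4-diacetoxyphenyl)-3-hydroxypropanoate F1. Mitsunobu etherification with phenol 9 (PPh3, DIAD, toluene, 0 °C) would invert the carbinol centre to give benzyl (S)-3-[3,5-bis(methoxymethoxy)phenoxy]-3-(3,4-diacetoxyphenyl)propanoate F2. Hydrogenolysis (H2, Pd/C, EtOAc) would give (S)-3-[3,5-bis(methoxymethoxy)phenoxy]-3-(3,4-diacetoxyphenyl)propanoic acid F3. Intramolecular Friedel–Crafts acylation through the mixed trifluoroacetic anhydride (TFAA, 2,6-di-tert-butyl-4-methylpyridine, CH2Cl2, −20 → 0 °C) on the phloroglucinol ring, ortho to the ether oxygen (both ortho positions are equivalent), would then return to 18.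

2. Step 4. The aryl β-lactone may be lost by decarboxylative fragmentation, ionisation of the benzylic C–O bond or elimination to the cinnamic acid during activation. The fallback sets out from 1 and comes back at 7, bypassing 3–6. It is a cinchona-alkaloid/Lewis-acid-catalysed ketene–aldehyde [2+2] cyclocondensation (acetyl chloride, i-Pr2NEt, O-trimethylsilylquinine or -quinidine, LiClO4, CH2Cl2–Et2O, −78 °C), with the alkaloid pseudo-enantiomer chosen to give the (S)-lactone. The four-membered ring would then be built in one step from the aldehyde instead of from the hydroxy acid.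

3. Step 7. Lithiation may occur between the two OMOM groups instead of next to the carbamate, and a MOM group may be lost to the silyl triflate. The fallback sets out from 9 and comes back at 16. Amine-mediated ortho-selective bromination (NBS, cat. i-Pr2NH, CH2Cl2, −78 → 0 °C) would give 2-bromo-3,5-bis(methoxymethoxy)phenol F4. O-Silylation (HMDS, THF, 65 °C) would give [2-bromo-3,5-bis(methoxymethoxy)phenoxy]trimethylsilane F5. Bromine–lithium exchange (n-BuLi, THF, −78 °C) followed by retro-Brook O→C silyl shift would give the lithium salt of 15, which is triflated in the flask (PhNTf2) to give 16.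

**Further compounds**
F1 | step 9 | benzyl (R)-3-(3,4-diacetoxyphenyl)-3-hydroxypropanoate | O=C(OCc1ccccc1)C[C@H](c1ccc(OC(C)=O)c(OC(C)=O)c1)O
F2 | step 9 | benzyl (S)-3-[3,5-bis(methoxymethoxy)phenoxy]-3-(3,4-diacetoxyphenyl)propanoate | O=C(OCc1ccccc1)C[C@@H](c1ccc(OC(C)=O)c(OC(C)=O)c1)Oc1cc(OCOC)cc(OCOC)c1
F3 | step 9 | (S)-3-[3,5-bis(methoxymethoxy)phenoxy]-3-(3,4-diacetoxyphenyl)propanoic acid | OC(=O)C[C@@H](c1ccc(OC(C)=O)c(OC(C)=O)c1)Oc1cc(OCOC)cc(OCOC)c1
F0 | step 4 | none | none
F4 | step 7 | 2-bromo-3,5-bis(methoxymethoxy)phenol | COCOc1cc(O)c(Br)c(OCOC)c1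
F5 | step 7 | [2-bromo-3,5-bis(methoxymethoxy)phenoxy]trimethylsilane | COCOc1cc(O[Si](C)(C)C)c(Br)c(OCOC)c1
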